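## Structural features

The target is a 3,8''-linked biflavanone. Unit 1 is a 5,7,3',4'-tetrahydroxyflavanone (rings A and C and the catechol ring B) whose C3 is bonded to C8'' of a naringenin unit (unit 2: phloroglucinol ring D, its pyranone ring and the 4-hydroxyphenyl ring E). Read from the structure, the configurations are 2R,3R,2''S. The ring B aryl on C2 and ring D on C3 are therefore cis on ring C, and C2 and C2'' have opposite local sense: unit 2 has the common 2S flavanone arrangement, unit 1 the 2R one. C2 and C3 are adjacent; C3 is both α to the C4 ketone and benzylic to the electron-rich ring D, so the cis pair is a kinetic arrangement that acid or base would turn into trans. Both pyranones are β-aryloxy ketones that open by retro-oxa-Michael reaction under base, which endangers C2 and C2''. The 7''-hydroxyl lies ortho to C8'' and can reach the C4 carbonyl, so acid threatens dehydration to a benzofuran. The C3–C8'' bond joins a tertiary carbon to an arene carbon flanked by O7'' and O1'' and is the most congested bond. The real difficulty is this hindered bond combined with a contra-thermodynamic cis C2/C3 pair and two C2-type centres of unlike sense. The key step uses the fact that O1–C2 (ring C) and O1''–C2'' (pyranone of unit 2) are each the β-aryloxy bond of a ketone, so both rings open formally to ortho-hydroxychalcones and C3–C8'' becomes the α-aryl bond of an open enone.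

## Logic of the disconnections

19 to 18. The seven aryl O–CH2Ph bonds are cut. Benzyl is the only phenol protection that leaves under neutral, non-epimerising conditions, which the cis C3 centre and the two openable pyranones require. The forward step must add hydrogen to nothing but these ethers.

18 to 16 (through 17). O1–C2 and O1''–C2'' are cut, opening both pyranones to enones; two rings and three stereocentres disappear and an achiral, fully conjugated compound remains. Two changes are made to the design of the open compound.
- In 16 the oxygen on C7'' is benzylated like all the others, so the only free hydroxyls are the two that must add. A free 7''-hydroxyl is a vinylogous acid that would pair with the amine of the catalyst, and it is a second phenol ortho to C8'' able to add to C2 or C4 of the upper enone.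
- Both enones of 16 carry their β-aryl group anti to the carbonyl, so a single chiral catalyst would be expected to give like configurations at C2 and C2''. The closure is therefore run as a relay of two pseudo-enantiomeric catalysts in one flask, which demands that the two enones close at clearly different rates.

16 to 14. The two phenolic O–H bonds are traced back to O–CH2OMe. The phenols have to be masked while the carbon skeleton is made, because a free ortho-hydroxyl next to an α-aryl enone closes without control under any base. The forward unmasking must use neither protic acid nor base.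

14 to 10 + 11. The C2=C3 double bond is cut in the aldol sense. This removes the congested trisubstituted alkene and one aryl aldehyde. The forward step must form the alkene at a CH2 group flanked by two di-ortho-substituted arenes and give the E isomer.

10 to 3 + 7. The C3–C8'' bond is cut between an enolate carbon and an aryl iodide. Both halves then derive from 2, so the oxygen patterns of rings A and D need no separate construction, and the iodine marks C8'' unambiguously. The forward coupling must tolerate an enone and join two hindered partners.

7 to 5 + 6, and 5 to 4 to 2. The C2''=C3'' bond of the lower enone is cut (aldol sense), then the acetal ether, then the C–I bond. Placing the aldehyde 6 before the fragment union means each aldehyde meets only one enolisable position. The iodination must go ortho to the free hydroxyl of 2.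

3 to 2 to 1. The acetal ether and two benzyl ethers are removed, leading to a catalogue triphenol; the forward benzylation must leave one chelated hydroxyl untouched.

## Other disconnections considered

Alternative 1: The cut removes C3–C8'' and C2–C3 together and leaves O1–C2 for later.
- Forward step: Rh2(OAc)4 would turn the diazoketone A2 into a dirhodium carbene. C8'' of the tribenzyl flavanone A3 would attack it, and the resulting enol would be intercepted by aldehyde 11 under a chiral BINOL-derived phosphoric acid to give the anti β-hydroxy ketone A1. Desilylation, ring closure with inversion at C2 (Mitsunobu) and hydrogenolysis would follow.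
- In its favour: two C–C bonds and two stereocentres arise in one convergent operation. C2'' is brought in with A3 and needs no asymmetric closure. The stereocentres are set in irreversible bond formations. On these three points it is better than the chosen plan.
- Against it here: trapping of such intermediates is established mainly for aryl diazoacetates with very electron-rich arenes. With an acceptor-only diazoketone and an acyl-deactivated arene, a simple 1,2-hydrogen shift to the two-component arylation product is the likely competitor. A3 offers C6'' as well as C8''. The closure needs clean inversion at a carbinol carbon bearing a dialkoxyphenyl group, which ionises easily, so cis is not secured. Fluoride desilylation invites retro-aldol cleavage.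
- Comparison: on structure the chosen plan fixes the 3,8'' site by the iodination of 2, which this alternative cannot. On mechanism the alternative avoids reversible closures. Step economy is about equal.

Alternative 2: The cut is C2–C3 alone, with O1–C2 already present as a benzylic ether.
- Forward step: Rh2(S-PTTL)4 would convert the diazoketone A5 into a carbene at C3 that inserts into an ortho O–CH2–aryl C–H bond, closing ring C and giving the cis chromanone A4.
- In its favour: cis-2,3 is the usual kinetic outcome of such insertions and is fixed in an irreversible C–C bond formation. The catalyst sets the absolute configuration, and C2'' comes from a preformed flavanone. For the cis problem and for the unlike sense of C2 and C2'' it is better than the chosen plan.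
- Against it here: A5 still needs the hindered C3–C8'' bond (no gain there) and a diazo transfer with base next to an openable flavanone. The carbene can attack the ether oxygen to give a five-membered oxonium ylide and then a [1,2]-benzyl shift (Stevens rearrangement). It can also add to the electron-rich benzyl rings. Six-membered insertion is less favoured than five-membered. The silyl ethers need fluoride, and two large benzylic groups are carried only as spectators.
- Comparison: the final hydrogenolysis is the same. The route to A5 is clearly longer than the route to 16.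

Alternative 3: The cut removes C3–C8'' and O1–C2 in one oxidative event.
- Forward step: laccase under air, or Ag2O, would oxidise the chalcone A7 and the flavanone A8. The chalcone α-carbon would couple with C8'', and the ortho-hydroxyl would add to the quinone methide to give A6.
- In its favour: it is by far the shortest route, needs no prefunctionalisation of C8'' and no protection at the reacting phenols, and follows the likely biosynthesis. On step economy it is clearly better than the chosen plan.
- Against it here: radical coupling gives no control over C6'' versus C8'', C–O coupling, or self-coupling of A7. Closure of the quinone methide is under thermodynamic control and should favour trans, so the cis compound A6 would be a minor isomer. Neither C2 nor C3 is controlled in the absolute sense, and the phenolic products remain oxidisable.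
- Comparison: the alternative is the more direct on structure. On mechanism the chosen plan offers handles for every selectivity, this one for none; a single enantiomer would rest on chromatography.

Key step: step 9

Remarks on the chemistry (assumptions):
- No constitutional error was found in the structures; the descriptors 2R,3R,2''S and the cis relation at C2/C3 follow from the target as drawn.
- Compounds 1, 6 and 11 are catalogue compounds (the C-acetyl derivative of phloroglucinol and the benzyl ethers of the two hydroxybenzaldehydes).
- Iodination of 2 is assumed to go ortho to the free hydroxyl, as is usual for 2-hydroxy-4,6-dialkoxyacetophenones.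
- T1 is the N-[3,5-bis(trifluoromethyl)phenyl]thiourea of 9-amino-9-deoxyepiquinidine or 9-amino-9-deoxyepiquinine; T2 is its pseudo-enantiomer.
- The member of this pair that gives 2''S is used as T1, and the one that gives 2R as T2; the senses are to be established on the first run.
- The unhindered lower enone is assumed to close much faster than the α-aryl enone; the relay rests on this.

Step 1
Reactants: 1 2',4',6'-trihydroxyacetophenone
Product: 2 1-[2,4-bis(benzyloxy)-6-hydroxyphenyl]ethan-1-one
Conditions: BnBr (2.1 equiv), K2CO3, DMF, rt
Reagents that add atoms: benzyl bromide, BrCc1ccccc1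
Why: Williamson etherification; the hydroxyl para to the acetyl group and one of the two equivalent ortho hydroxyls should be alkylated, while the last ortho hydroxyl is held in a hydrogen bond to the carbonyl and stays free.

Step 2
Reactants: 2 1-[2,4-bis(benzyloxy)-6-hydroxyphenyl]ethan-1-one
Product: 3 1-[2,4-bis(benzyloxy)-6-(methoxymethoxy)phenyl]ethan-1-one
Conditions: NaH (1.05 equiv), THF–DMF, 0 °C; MOMCl, 0 °C to rt
Reagents that add atoms: chloromethyl methyl ether, COCCl
Why: O-alkylation of the sodium phenoxide; the phenol is far more acidic than the methyl ketone, so one equivalent of NaH should give the phenoxide only, and the acetal ether is inert to enolates, zerovalent palladium and amidine base.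

Step 3
Reactants: 2 1-[2,4-bis(benzyloxy)-6-hydroxyphenyl]ethan-1-one
Product: 4 1-[4,6-bis(benzyloxy)-2-hydroxy-3-iodophenyl]ethan-1-one
Conditions: N-iodosuccinimide (1.05 equiv), CH2Cl2–MeCN, 0 °C, dark
Reagents that add atoms: N-iodosuccinimide, O=C1CCC(=O)N1I
Why: Electrophilic aromatic iodination; the free chelated hydroxyl should direct iodine to its ortho position. This carbon is the future C8'', with the future O1'' (free) on one side and O7'' (benzylated) on the other, so the 3,8'' linkage is fixed here.

Step 4
Reactants: 4 1-[4,6-bis(benzyloxy)-2-hydroxy-3-iodophenyl]ethan-1-one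
Product: 5 1-[4,6-bis(benzyloxy)-3-iodo-2-(methoxymethoxy)phenyl]ethan-1-one
Conditions: NaH (1.05 equiv), THF–DMF, 0 °C; MOMCl, 0 °C to rt
Reagents that add atoms: chloromethyl methyl ether, COCCl
Why: O-alkylation of the sodium phenoxide as in step 2; the flanked hydroxyl reacts as its anion, and the aryl iodide is inert.

Step 5
Reactants: 5 1-[4,6-bis(benzyloxy)-3-iodo-2-(methoxymethoxy)phenyl]ethan-1-one; 6 4-(benzyloxy)benzaldehyde
Product: 7 (E)-1-[4,6-bis(benzyloxy)-3-iodo-2-(methoxymethoxy)phenyl]-3-[4-(benzyloxy)phenyl]prop-2-en-1-one
Conditions: KOH (aq), EtOH–THF, rt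
Reagents that add atoms: none
Why: Claisen–Schmidt condensation of a methyl ketone with a non-enolisable aldehyde; dehydration should give the E enone. With the hydroxyl masked no flavanone can form, and the iodide and acetal ether are stable to hydroxide at room temperature.

Step 6
Reactants: 3 1-[2,4-bis(benzyloxy)-6-(methoxymethoxy)phenyl]ethan-1-one; 7 iodochalcone
Product: 10 ketone–chalcone coupling product (full name in the compound list), via lithium enolate 8 (not isolated), via chlorozinc enolate 9 (not isolated)
Conditions: LiN(SiMe3)2, THF, −78 °C; ZnCl2, −78 to 0 °C; 7, Pd(dba)2 (5 mol%), P(t-Bu)3 (6 mol%), THF, rt to 45 °C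
Reagents that add atoms: none
Why: Negishi-type α-arylation of a ketone zinc enolate: zerovalent palladium inserts into the C–I bond, the enolate transmetalates and reductive elimination forms the future C3–C8'' bond. Compound 7 has no acidic C–H, so only one enolate exists, and a zinc enolate is a poor Michael donor, which should spare the enone.

Step 7
Reactants: 10 ketone–chalcone coupling product; 11 3,4-bis(benzyloxy)benzaldehyde
Product: 14 bis-chalcone bis(methoxymethyl) ether, via lithium aldolate 12 (not isolated), via acetoxy ketone 13 (not isolated)
Conditions: LiN(SiMe3)2, THF, −78 °C; 11; Ac2O, −78 to 0 °C; DBU, rt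
Reagents that add atoms: none
Why: Aldol addition at the only acidic position (the CH2 between the ketone and ring D), acetylation of the aldolate in the flask to block retro-aldol cleavage, then E1cB elimination. The E isomer, with the aroyl group anti to the ring B aryl, is expected as the less strained alkene.

Step 8
Reactants: 14 bis-chalcone bis(methoxymethyl) ether
Product: 16 open bis-chalcone diphenol, via bis(trimethylsilyl) ether 15 (not isolated)
Conditions: Me3SiOTf, 2,2'-bipyridyl, MeCN–CH2Cl2, 0 °C; H2O, 0 °C
Reagents that add atoms: none
Why: Cleavage of aryl methoxymethyl ethers by silyl transfer: the buffered silyl triflate converts each acetal ether into an aryl silyl ether (the methoxymethyl group leaves on the pyridine nitrogen) and water then frees the phenols. Neither protic acid nor base is present, so the enones should not close and O1''–H is not driven onto the C4 carbonyl; benzyl ethers are inert.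

Step 9
Reactants: 16 open bis-chalcone diphenol
Product: 18 hepta-O-benzyl (2R,3R,2''S)-biflavanone, via flavanone–chalcone 17 (not isolated)
Conditions: T1 (10 mol%), toluene, −20 °C; sulfonic acid resin, filter; T2 (20 mol%), toluene, 0 °C; sulfonic acid resin, filter
Reagents that add atoms: none
Why: Proposed new method: the closest known reaction is the enantioselective oxa-Michael cyclisation of ortho-hydroxychalcones to flavanones with cinchona-derived thiourea–amine catalysts; its use on an α-aryl enone with stereoselective protonation at C3, and as a two-ring relay, is new. In each closure the quinuclidine nitrogen takes up the proton of the chelated phenol while the thiourea N–H bonds hold the enone carbonyl, the aryloxide adds to the β-carbon in a 6-endo-trig manner, and the enol so formed is protonated by the quinuclidinium ion. The unhindered lower enone should close first (pyranone of unit 2, O1''–C2''), and T1 sets C2'' (S) by selecting the face of C2'' that the aryloxide attacks. After T1 has been bound to the acid resin, the pseudo-enantiomer T2 closes the slower α-aryl enone (ring C, O1–C2) with the opposite sense, as C2 (R) requires. C3 (R) is set in the same closure by the substrate: in the C3=C4 enol, allylic strain with ring D forces the C2 aryl group pseudo-axial and the proton enters anti to it, which gives the 2,3-cis product under kinetic control. Site selectivity is secured by the substrate: every other oxygen is benzylated so only O1 and O1'' can add, O1'' is tied up in its ring before the upper enone reacts and so cannot add to C2 or C4, and each β-carbon lies within reach of one phenol only. Low temperature, short contact time and removal of the amine on the resin are needed because retro-oxa-Michael opening and enolisation at C3 lead towards the trans, stereorandom mixture.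

Step 10
Reactants: 18 hepta-O-benzyl (2R,3R,2''S)-biflavanone
Product: 19 (2R,3R)-2-(3,4-dihydroxyphenyl)-3-[(2S)-5,7-dihydroxy-2-(4-hydroxyphenyl)-4-oxochroman-8-yl]-5,7-dihydroxychroman-4-one
Conditions: H2 (1 atm), palladium on carbon (10% Pd/C), EtOAc–MeOH, rt
Reagents that add atoms: none
Why: Hydrogenolysis of the seven aryl benzyl ethers on palladium under neutral conditions, so C3 should not epimerise and neither pyranone should open. The reaction is stopped when uptake ceases, to spare the benzylic C2–O1 and C2''–O1'' bonds and the ketones.

## Compound list

1 | 1-(2,4,6-trihydroxyphenyl)ethan-1-one | CC(=O)c1c(O)cc(O)cc1O | starting material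
2 | 1-[2,4-bis(benzyloxy)-6-hydroxyphenyl]ethan-1-one | CC(=O)c1c(O)cc(OCc2ccccc2)cc1OCc1ccccc1 | intermediate
3 | 1-[2,4-bis(benzyloxy)-6-(methoxymethoxy)phenyl]ethan-1-one | CC(=O)c1c(OCOC)cc(OCc2ccccc2)cc1OCc1ccccc1 | intermediate
4 | 1-[4,6-bis(benzyloxy)-2-hydroxy-3-iodophenyl]ethan-1-one | CC(=O)c1c(O)c(I)c(OCc2ccccc2)cc1OCc1ccccc1 | intermediate
5 | 1-[4,6-bis(benzyloxy)-3-iodo-2-(methoxymethoxy)phenyl]ethan-1-one | CC(=O)c1c(OCOC)c(I)c(OCc2ccccc2)cc1OCc1ccccc1 | intermediate
6 | 4-(benzyloxy)benzaldehyde | O=Cc1ccc(OCc2ccccc2)cc1 | starting material
7 | (E)-1-[4,6-bis(benzyloxy)-3-iodo-2-(methoxymethoxy)phenyl]-3-[4-(benzyloxy)phenyl]prop-2-en-1-one | O=C(/C=C/c1ccc(OCc2ccccc2)cc1)c1c(OCOC)c(I)c(OCc2ccccc2)cc1OCc1ccccc1 | intermediate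
8 | lithium enolate of 3 (not isolated) | [Li]OC(=C)c1c(OCOC)cc(OCc2ccccc2)cc1OCc1ccccc1 | intermediate
9 | chlorozinc enolate of 3 (not isolated) | Cl[Zn]OC(=C)c1c(OCOC)cc(OCc2ccccc2)cc1OCc1ccccc1 | intermediate
10 | (E)-1-[4,6-bis(benzyloxy)-3-{2-[2,4-bis(benzyloxy)-6-(methoxymethoxy)phenyl]-2-oxoethyl}-2-(methoxymethoxy)phenyl]-3-[4-(benzyloxy)phenyl]prop-2-en-1-one | O=C(/C=C/c1ccc(OCc2ccccc2)cc1)c1c(OCOC)c(CC(=O)c2c(OCOC)cc(OCc3ccccc3)cc2OCc2ccccc2)c(OCc2ccccc2)cc1OCc1ccccc1 | intermediate
11 | 3,4-bis(benzyloxy)benzaldehyde | O=Cc1ccc(OCc2ccccc2)c(OCc2ccccc2)c1 | starting material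
12 | lithium aldolate of 10 with 11, mixture of diastereomers (not isolated) | [Li]OC(c1ccc(OCc2ccccc2)c(OCc2ccccc2)c1)C(C(=O)c1c(OCOC)cc(OCc2ccccc2)cc1OCc1ccccc1)c1c(OCc2ccccc2)cc(OCc2ccccc2)c(C(=O)/C=C/c2ccc(OCc3ccccc3)cc2)c1OCOC | intermediate
13 | β-acetoxy ketone from 12, mixture of diastereomers (not isolated) | CC(=O)OC(c1ccc(OCc2ccccc2)c(OCc2ccccc2)c1)C(C(=O)c1c(OCOC)cc(OCc2ccccc2)cc1OCc1ccccc1)c1c(OCc2ccccc2)cc(OCc2ccccc2)c(C(=O)/C=C/c2ccc(OCc3ccccc3)cc2)c1OCOC | intermediate
14 | open bis-chalcone with both enones E, methoxymethyl ethers on O1 and O1'', benzyl ethers on the other seven oxygens | O=C(c1c(OCOC)cc(OCc2ccccc2)cc1OCc1ccccc1)/C(=C/c1ccc(OCc2ccccc2)c(OCc2ccccc2)c1)c1c(OCc2ccccc2)cc(OCc2ccccc2)c(C(=O)/C=C/c2ccc(OCc3ccccc3)cc2)c1OCOC | intermediate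
15 | bis(trimethylsilyl) ether corresponding to 14 (not isolated) | O=C(c1c(O[Si](C)(C)C)cc(OCc2ccccc2)cc1OCc1ccccc1)/C(=C/c1ccc(OCc2ccccc2)c(OCc2ccccc2)c1)c1c(OCc2ccccc2)cc(OCc2ccccc2)c(C(=O)/C=C/c2ccc(OCc3ccccc3)cc2)c1O[Si](C)(C)C | intermediate
16 | open bis-chalcone with free hydroxyls at the future O1 and O1'' and seven benzyl ethers | O=C(c1c(O)cc(OCc2ccccc2)cc1OCc1ccccc1)/C(=C/c1ccc(OCc2ccccc2)c(OCc2ccccc2)c1)c1c(OCc2ccccc2)cc(OCc2ccccc2)c(C(=O)/C=C/c2ccc(OCc3ccccc3)cc2)c1O | intermediate
17 | (2S)-5,7-bis(benzyloxy)-2-[4-(benzyloxy)phenyl]chroman-4-one carrying at C8 the open α-aryl enone of unit 1 (not isolated) | O=C1C[C@@H](c2ccc(OCc3ccccc3)cc2)Oc2c1c(OCc1ccccc1)cc(OCc1ccccc1)c2/C(=C\c1ccc(OCc2ccccc2)c(OCc2ccccc2)c1)C(=O)c1c(O)cc(OCc2ccccc2)cc1OCc1ccccc1 | intermediate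
18 | hepta-O-benzyl ether of the target, (2R,3R,2''S) | O=C1C[C@@H](c2ccc(OCc3ccccc3)cc2)Oc2c1c(OCc1ccccc1)cc(OCc1ccccc1)c2[C@H]1C(=O)c2c(OCc3ccccc3)cc(OCc3ccccc3)cc2O[C@H]1c1ccc(OCc2ccccc2)c(OCc2ccccc2)c1 | intermediate
19 | (2R,3R)-2-(3,4-dihydroxyphenyl)-3-[(2S)-5,7-dihydroxy-2-(4-hydroxyphenyl)-4-oxochroman-8-yl]-5,7-dihydroxychroman-4-one | O=C1C[C@@H](c2ccc(O)cc2)Oc2c1c(O)cc(O)c2[C@H]1C(=O)c2c(O)cc(O)cc2O[C@H]1c1ccc(O)c(O)c1 | target

## Step count and least certain steps

Total: 10 steps. Longest linear sequence: 9 steps (1, 2, 4, 5, 7, 10, 14, 16, 18, 19).

**Step 9 (key step, new method).**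
- What may go wrong: the level of facial selectivity in the closure of the α-aryl enone may be inadequate; the rate difference between the two enones may be too small, so that T1 also closes ring C; C3 may enolise and drift from cis to trans; T2 may slowly reopen the first-formed pyranone.
- Fallback (known chemistry, from 16 back to 18): control by the catalyst is given up. Compound 16 is closed with an achiral tertiary amine (1,4-diazabicyclo[2.2.2]octane, toluene, low temperature), the ordinary amine-mediated chalcone cyclisation, and stopped at the kinetic stage to give the stereoisomer mixture F1. The cis isomers are separated from trans on silica, and 18 is isolated by preparative HPLC on a chiral stationary phase. Unwanted isomers are reopened with KOH in ethanol to the phenolate of 16 and recycled.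

**Step 6.**
- What may go wrong: conjugate addition of the zinc enolate to the enone of 7, or slow oxidative addition at the doubly flanked iodide with loss of iodine by protonation.
- Fallback (from 5 and 9 back to 10): the order of bond formation is changed. Enolate 9 is coupled with the iodo ketone 5, which has no enone, to give the diketone F2. Claisen–Schmidt condensation of F2 with 6 (KOH, EtOH) should then take place at the unhindered methyl ketone and not at the flanked CH2, giving 10.

**Step 7.**
- What may go wrong: an unfavourable aldol equilibrium at the congested CH2 with retro-aldol cleavage before acetylation, or formation of an E/Z mixture on elimination.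
- Fallback (from 10 back to 14): the alkene is built by a different bond. The enolate of 10 is aminomethylated with dimethyl(methylidene)ammonium iodide to the Mannich base F3. Quaternisation with MeI and mild base gives the α-methylene ketone F4. Heck arylation of F4 with 1,2-bis(benzyloxy)-4-iodobenzene (Pd(OAc)2, P(o-tol)3, Et3N, DMF) should then give 14 with the new aryl anti to the carbonyl.

**Step 8.**
- What may go wrong: uncatalysed closure of the freed phenols during work-up, acid-triggered attack of O1''–H on the C4 carbonyl, or incomplete cleavage of the flanked acetal ether.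
- Fallback (from 15 to 18, passing through 16 in the flask only): the silyl ether 15 is isolated by non-aqueous work-up, and the phenols are released by methanol in the flask of step 9 in the presence of T1. The relay then proceeds as in step 9. No new compound arises (F0).

**Step 10.**
- What may go wrong: hydrogenolysis of the benzylic C2–O1 and C2''–O1'' bonds, reduction of the ketones, or epimerisation at C3 on the metal.
- Fallback (from 18 to 19): non-reductive debenzylation with BCl3 and pentamethylbenzene as cation scavenger in CH2Cl2 at −78 °C. No new compound arises (F0).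

## Further compounds

F1 | step 9 | hepta-O-benzyl biflavanone with the constitution of 18, mixture of stereoisomers | O=C1CC(c2ccc(OCc3ccccc3)cc2)Oc2c1c(OCc1ccccc1)cc(OCc1ccccc1)c2C1C(=O)c2c(OCc3ccccc3)cc(OCc3ccccc3)cc2OC1c1ccc(OCc2ccccc2)c(OCc2ccccc2)c1
F2 | step 6 | 1-[4,6-bis(benzyloxy)-3-{2-[2,4-bis(benzyloxy)-6-(methoxymethoxy)phenyl]-2-oxoethyl}-2-(methoxymethoxy)phenyl]ethan-1-one | CC(=O)c1c(OCOC)c(CC(=O)c2c(OCOC)cc(OCc3ccccc3)cc2OCc2ccccc2)c(OCc2ccccc2)cc1OCc1ccccc1
F3 | step 7 | Mannich base of 10 (dimethylaminomethyl group on the carbon between the ketone and ring D, racemic) | O=C(/C=C/c1ccc(OCc2ccccc2)cc1)c1c(OCOC)c(C(CN(C)C)C(=O)c2c(OCOC)cc(OCc3ccccc3)cc2OCc2ccccc2)c(OCc2ccccc2)cc1OCc1ccccc1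
F4 | step 7 | α-methylene ketone from 10 | O=C(/C=C/c1ccc(OCc2ccccc2)cc1)c1c(OCOC)c(C(=C)C(=O)c2c(OCOC)cc(OCc3ccccc3)cc2OCc2ccccc2)c(OCc2ccccc2)cc1OCc1ccccc1
F0 | step 8 | none | none
F0 | step 10 | none | none
A1 | alternative 1 | anti β-hydroxy ketone (2S,3R,2''S) with rings A and B and unit 2 on C3 | O=C1C[C@@H](c2ccc(OCc3ccccc3)cc2)Oc2c1c(OCc1ccccc1)cc(OCc1ccccc1)c2[C@H]([C@H](O)c1ccc(OCc2ccccc2)c(OCc2ccccc2)c1)C(=O)c1c(O[Si](C)(C)C(C)(C)C)cc(OCc2ccccc2)cc1O[Si](C)(C)C(C)(C)C
A2 | alternative 1 | 1-[4-(benzyloxy)-2,6-bis(tert-butyldimethylsilyloxy)phenyl]-2-diazoethan-1-one | [N-]=[N+]=CC(=O)c1c(O[Si](C)(C)C(C)(C)C)cc(OCc2ccccc2)cc1O[Si](C)(C)C(C)(C)C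
A3 | alternative 1 | (2S)-5,7-bis(benzyloxy)-2-[4-(benzyloxy)phenyl]chroman-4-one | O=C1C[C@@H](c2ccc(OCc3ccccc3)cc2)Oc2cc(OCc3ccccc3)cc(OCc3ccccc3)c12
A4 | alternative 2 | cis-2,3-disubstituted chromanone with silyl ethers on unit 2 and benzyl-type ethers on unit 1 | O=C1C[C@@H](c2ccc(O[Si](C)(C)C(C)(C)C)cc2)Oc2c1c(O[Si](C)(C)C(C)(C)C)cc(O[Si](C)(C)C(C)(C)C)c2[C@H]1C(=O)c2c(OCc3ccc(OCc4ccccc4)c(OCc4ccccc4)c3)cc(OCc3ccc(OCc4ccccc4)c(OCc4ccccc4)c3)cc2O[C@H]1c1ccc(OCc2ccccc2)c(OCc2ccccc2)c1
A5 | alternative 2 | diazoketone with the diazo carbon between C8'' of the silylated (2S)-flavanone and the 2,4,6-tris[(3,4-dibenzyloxybenzyl)oxy]benzoyl group | O=C1C[C@@H](c2ccc(O[Si](C)(C)C(C)(C)C)cc2)Oc2c1c(O[Si](C)(C)C(C)(C)C)cc(O[Si](C)(C)C(C)(C)C)c2C(=[N+]=[N-])C(=O)c1c(OCc2ccc(OCc3ccccc3)c(OCc3ccccc3)c2)cc(OCc2ccc(OCc3ccccc3)c(OCc3ccccc3)c2)cc1OCc1ccc(OCc2ccccc2)c(OCc2ccccc2)c1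
A6 | alternative 3 | tetra-O-benzyl ether of the target (5,7,3',4'''-benzylated) | O=C1C[C@@H](c2ccc(OCc3ccccc3)cc2)Oc2c1c(O)cc(O)c2[C@H]1C(=O)c2c(OCc3ccccc3)cc(OCc3ccccc3)cc2O[C@H]1c1ccc(O)c(OCc2ccccc2)c1
A7 | alternative 3 | (E)-1-[2,4-bis(benzyloxy)-6-hydroxyphenyl]-3-[3-(benzyloxy)-4-hydroxyphenyl]prop-2-en-1-one | O=C(/C=C/c1ccc(O)c(OCc2ccccc2)c1)c1c(O)cc(OCc2ccccc2)cc1OCc1ccccc1
A8 | alternative 3 | (2S)-2-[4-(benzyloxy)phenyl]-5,7-dihydroxychroman-4-one | O=C1C[C@@H](c2ccc(OCc3ccccc3)cc2)Oc2cc(O)cc(O)c12
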